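0.5 is the zero of my scale: on a complex with two equal, independent sites, that is the ratio of the second exchange's rate coefficient to the first's.

| flask | starting complex | incoming ligand | remark | time |
|---|---|---|---|---|
| gamma | 2 M | 0.60 equiv | run made earlier |  |
| theta | 2 M | 0.79 equiv | run made earlier |  |
| delta | 2 M | 1.2 equiv | run made earlier |  |
| amber | 2.0 M | 0.500 equiv |  | 8.0 h |
| green | 2.0 M | 1.50 equiv |  | 8.0 h |

| run | time / h | complex with two exchanged / % | complex with one exchanged / % |
|---|---|---|---|
| gamma | 0.500 | 0 | 12.0 |
| gamma | 1.33 | 2.0 | 20.6 |
| gamma | 2.50 | 2.9 | 22.6 |
| gamma | 4.00 | 5.4 | 22.3 |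
| gamma | 6.00 | 5.7 | 19.9 |
| theta | 0.500 | 1.6 | 15.1 |
| theta | 1.33 | 2.4 | 25.2 |
| theta | 2.50 | 5.3 | 28.9 |
| theta | 4.00 | 8.1 | 28.0 |
| theta | 6.00 | 9.0 | 24.8 |
| delta | 0.500 | 1.8 | 21.3 |
| delta | 1.33 | 5.9 | 34.2 |
| delta | 2.50 | 11.4 | 35.6 |
| delta | 4.00 | 16.6 | 34.9 |
| delta | 6.00 | 22.3 | 30.8 |

(scatter of a reading: 0.5 percentage points)

- the earlier runs were read with a standard deviation of 0.5 percentage points

* which of these holds the largest part of the starting complex at the end of amber (complex with one exchanged / complex with two exchanged / starting complex)
* which of these holds the largest part of the starting complex at the end of green (complex with one exchanged / complex with two exchanged / starting complex)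
* amount of complex with two exchanged at the end of green, in percent of the starting complex charged

I work in fractions of the charge, take each rate as coefficient times complex times free ligand, and get the ligand by difference. In the delta run, the first half hour gives the first exchange 0.482 /h, and the next interval gives the second 0.211 /h. Their quotient, read off scattered readings, is 0.437: the step ratio, a selectivity factor between the exchanges. The ligand cancels, so the second exchange runs at the first's rate times step ratio times one-exchanged over starting complex.

With these two exchanges alone, one-exchanged would peak at a ratio of 2.29 to starting complex. Yet in delta its highest reading is 35.6% at 2.50 h, when its ratio to all the unread charge is 0.672. If all that charge were starting complex, the second exchange in delta would take 0.294 of what the first makes, less than the first makes, so I expect a further path and do not read the unread charge as starting complex.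

The forecast names starting complex for amber and starting complex for green, with 36% two-exchanged in green, “nearly tied” with starting complex at 37%.

Of the three species asked, starting complex leads amber, and complex with two exchanged leads green at 36.7%, with starting complex at 3.62%.

    crystals ⇌ leaving ligand, rate k1*(cs1 - [leaving ligand]) while solid is left; crystals form when [leaving ligand] > cs1 (solubility = 0.0770 M, k = 0.00110 /s)
    starting complex + complex with one exchanged → side product (k = 4.70 × 10⁻⁵ /M/s)
    starting complex + incoming ligand ⇌ leaving ligand + complex with one exchanged (K = 2.90, k = 7.80 × 10⁻⁵ /M/s)
    complex with one exchanged + incoming ligand ⇌ leaving ligand + complex with two exchanged (K = 91.0, k = 3.30 × 10⁻⁵ /M/s)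

Green has not come to rest at 8.00 h: by 80.0 h, one-exchanged falls from 25.8% to 2.09%, two-exchanged rises from 36.7% to 59.7%, and side product moves from 33.9% to 37.9%. At 8.00 h, the step ratio with green's fractions gives 3.11 for the second exchange's forward rate over the first's.

In the same flask as green with 1.2 M of starting complex, the same reckoning at 8.00 h gives 1.66, below green's. That neighbour flask holds 27.9% two-exchanged, and complex with one exchanged leads.

Readings and results were computed with made-up constants; the scatter is artificial.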